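Prostanoid numbering is used (ester carbon C1; ring C8–C12). Everything rests on removing C10 together with its chlorine from the α-chloroenone C9(=O)–C10(Cl)=C11H of the cyclopentenone ring as dichlorocarbene. This leaves a cyclobutene enol ether, the silyl ether of (R)-1-allyl-3-ethoxycyclobut-2-en-1-ol, whose C9=C11 bond is the only electron-rich alkene. In one operation, carbene addition and opening of the resulting bicyclo[2.1.0]pentane expand the four-membered ring. The same operation creates the carbonyl, the ring alkene and the C–Cl bond. The carbinol centre C12, set earlier by catalytic asymmetric allylation of 3-ethoxycyclobutenone, is untouched. Z-selective cross-metathesis and aldol–elimination then attach both chains.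

Key step: step 3

Assumption: one enantiomer of the ligand in step 2 is taken to deliver allyl to the carbonyl face that gives (R)-6, by analogy with simple cyclic enones; an assay shows which, and both are equally available.

Step 1
Reactants: 1 ethoxyacetylene; 2 acetyl chloride
Product: 4 3-ethoxycyclobut-2-en-1-one, via ketene 3 (not isolated)
Conditions: 2 added slowly to 1, Et3N, Et2O, 0 °C to rt
Reagents that add atoms: none
Why: Ketene, released from acetyl chloride by dehydrochlorination, is trapped by the strongly nucleophilic ynol ether in a thermal [2+2] ketene–alkyne cycloaddition, in which the unsubstituted alkyne carbon bonds to the ketene carbonyl carbon so that only the 3-ethoxy regioisomer can form.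

Step 2
Reactants: 4 3-ethoxycyclobut-2-en-1-one; 5 allyltrimethoxysilane
Product: 7 (R)-{[3-ethoxy-1-(prop-2-en-1-yl)cyclobut-2-en-1-yl]oxy}triethylsilane, via cyclobutenol 6 (not isolated)
Conditions: AgF (5 mol %), DIFLUORPHOS (5 mol %, enantiomer chosen for the R configuration of 6), MeOH (1 equiv), THF, −78 °C; then 2,6-lutidine, Et3SiOTf, −78 to −40 °C, same flask
Reagents that add atoms: triethylsilyl trifluoromethanesulfonate, CC[Si](CC)(CC)OS(=O)(=O)C(F)(F)F
Why: Catalytic asymmetric Sakurai–Hosomi allylation, in which the chiral allylsilver species adds 1,2 through a cyclic transition state to the strained carbonyl (strain release offsets the vinylogous-ester deactivation, and enolisation is excluded because the enolate would be a cyclobutadiene), the ligand selects the carbonyl face and so sets C12, and protic turnover plus cold silylation avoids a long-lived alkoxide that could ring-open or undergo an anionic oxy-Cope shift.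

Step 3
Reactants: 7 (R)-{[3-ethoxy-1-(prop-2-en-1-yl)cyclobut-2-en-1-yl]oxy}triethylsilane
Product: 10 (R)-2-chloro-4-(prop-2-en-1-yl)-4-(triethylsilyloxy)cyclopent-2-en-1-one, via dichlorobicyclopentane 8 (not isolated), via oxocarbenium chloride 9 (not isolated)
Conditions: CHCl3, KOtBu, pentane, −30 to 0 °C; then aq. oxalic acid, THF, 0 °C
Reagents that add atoms: chloroform, ClC(Cl)Cl; water, O
Why: Electrophilic dichlorocarbene, made by α-elimination from chloroform, adds in a concerted [2+1] cheletropic step to the most electron-rich alkene, the C9=C11 enol ether, to give bicyclo[2.1.0]pentane 8 (three-membered ring closed by [2+1] addition; attack on either face leads on to the same product). The endo chloride of 8 then leaves with disrotatory two-electron electrocyclic opening of the strained central C9–C11 bond (cyclopropyl-to-allyl cation rearrangement), so the five-membered ring arises not by a closure but by cleavage of the zero bridge, and the carbene carbon becomes C10 with its remaining chlorine. The ethoxy group stabilises the cation as oxocarbenium ion 9 and fixes the carbonyl at C9, and mild aqueous acid hydrolyses 9 (or its covalent chloride or tert-butoxide adducts) to enone 10. The closest known reaction types are the dihalocarbene ring expansion of cyclic enol ethers and silyl enol ethers to α-halo enones and the spontaneous opening of 5,5-dihalobicyclo[2.1.0]pentanes to 2-halocyclopentenyl halides. No lasting stereocentre is created, the two bridgehead centres of 8 disappear again, and none of the four bonds at C12 is broken, so its configuration is kept. The step needs chemoselectivity for the enol ether over the monosubstituted allyl alkene, which the large rate difference of an electrophilic carbene for these two alkenes secures (the reason why the cross-metathesis comes afterwards), and regiochemistry, which the position of the ethoxy group secures.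

Step 4
Reactants: 10 (R)-2-chloro-4-(prop-2-en-1-yl)-4-(triethylsilyloxy)cyclopent-2-en-1-one; 11 hept-1-ene
Product: 12 (R)-2-chloro-4-[(2Z)-oct-2-en-1-yl]-4-(triethylsilyloxy)cyclopent-2-en-1-one
Conditions: 11 (excess), Z-selective Grubbs catalyst Ru(NO3)(=CH-C6H4-2-OiPr)[cyclometalated 1-(1-adamantyl)-3-(2,6-diisopropylphenyl)imidazolin-2-ylidene] (5 mol %), THF, 35 °C, ethene removed under static vacuum
Reagents that add atoms: none
Why: Z-selective olefin cross-metathesis, in which only the terminal allyl alkene engages the ruthenium alkylidene (the trisubstituted, electron-poor chloroenone alkene is inert) and the cyclometalated catalyst enforces a side-bound all-syn metallacyclobutane that releases the (Z)-C14=C15 alkene under kinetic control.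

Step 5
Reactants: 13 methyl hex-5-enoate; 14 (E)-but-2-enal
Product: 15 methyl (E)-7-oxohept-5-enoate
Conditions: 14 (excess), second-generation Hoveyda–Grubbs catalyst (2 mol %), CH2Cl2, 40 °C
Reagents that add atoms: none
Why: Cross-metathesis of a terminal alkene with an electron-poor enal partner is selective for the cross product and gives the (E)-enal under thermodynamic control, which sets the C5=C6 geometry.

Step 6
Reactants: 12 (R)-2-chloro-4-[(2Z)-oct-2-en-1-yl]-4-(triethylsilyloxy)cyclopent-2-en-1-one; 15 methyl (E)-7-oxohept-5-enoate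
Product: 16 methyl (5E)-7-[(5R)-3-chloro-5-[(2Z)-oct-2-en-1-yl]-2-oxo-5-(triethylsilyloxy)cyclopent-3-en-1-yl]-7-hydroxyhept-5-enoate (mixture of diastereomers at C7 and C8)
Conditions: LiN(iPr)2, THF, −78 °C; then 15; AcOH quench at −78 °C
Reagents that add atoms: none
Why: Kinetic deprotonation can occur only at C8 (C10 and C12 carry no hydrogen), loss of the β-silyloxy group from the enolate would give an antiaromatic cyclopentadienone and is therefore slow at −78 °C, and the lithium enolate adds 1,2 to the enal in a directed aldol addition whose new centres at C7 and C8 need no control because both vanish in step 7.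

Step 7
Reactants: 16 methyl (5E)-7-[(5R)-3-chloro-5-[(2Z)-oct-2-en-1-yl]-2-oxo-5-(triethylsilyloxy)cyclopent-3-en-1-yl]-7-hydroxyhept-5-enoate
Product: 18 methyl (5E,7E)-7-[(2S)-4-chloro-2-[(2Z)-oct-2-en-1-yl]-5-oxo-2-(triethylsilyloxy)cyclopent-3-en-1-ylidene]hept-5-enoate, via allylic mesylate 17 (not isolated)
Conditions: MsCl, Et3N (excess), CH2Cl2, −20 °C to rt
Reagents that add atoms: methanesulfonyl chloride, CS(=O)(=O)Cl (its atoms stay only in 17)
Why: Mesylation followed by E1cB elimination through the C8 enolate funnels all aldol diastereomers into the conjugated dienone, the (7E) geometry being favoured because in the eliminating enolate the alkenyl chain avoids the in-plane enolate oxygen and turns towards C12, whose substituents lie above and below the ring plane (the change of descriptor at C12 from R to S reflects only the new priority of C8).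

Step 8
Reactants: 18 methyl (5E,7E)-7-[(2S)-4-chloro-2-[(2Z)-oct-2-en-1-yl]-5-oxo-2-(triethylsilyloxy)cyclopent-3-en-1-ylidene]hept-5-enoate
Product: 19 methyl (5E,7E)-7-[(2S)-4-chloro-2-hydroxy-2-[(2Z)-oct-2-en-1-yl]-5-oxocyclopent-3-en-1-ylidene]hept-5-enoate (target)
Conditions: HF·pyridine, THF, 0 °C
Reagents that add atoms: none
Why: Fluoride-driven cleavage of the tertiary triethylsilyl ether under buffered, weakly acidic conditions breaks only the O–Si bond, so the methyl ester, the cross-conjugated chlorodienone, all three alkene geometries and the configuration at C12 are retained.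

Compound list
1 | ethoxyacetylene | CCOC#C | starting material
2 | acetyl chloride | CC(=O)Cl | starting material
3 | ketene | C=C=O | intermediate
4 | 3-ethoxycyclobut-2-en-1-one | CCOC1=CC(=O)C1 | intermediate
5 | allyltrimethoxysilane | C=CC[Si](OC)(OC)OC | starting material
6 | (R)-3-ethoxy-1-(prop-2-en-1-yl)cyclobut-2-en-1-ol | C=CC[C@]1(O)C=C(OCC)C1 | intermediate
7 | (R)-{[3-ethoxy-1-(prop-2-en-1-yl)cyclobut-2-en-1-yl]oxy}triethylsilane | C=CC[C@]1(O[Si](CC)(CC)CC)C=C(OCC)C1 | intermediate
8 | 5,5-dichloro-1-ethoxy-3-(prop-2-en-1-yl)-3-(triethylsilyloxy)bicyclo[2.1.0]pentane (carbinol carbon as in 7, both bridgehead facial isomers) | C=CC[C@]1(O[Si](CC)(CC)CC)C2C(Cl)(Cl)C2(OCC)C1 | intermediate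
9 | O-ethyl oxocarbenium chloride of 10 (2-chloro-1-ethoxycyclopentenyl cation ion pair) | C=CC[C@]1(O[Si](CC)(CC)CC)C=C(Cl)C(=[O+]CC)C1.[Cl-] | intermediate
10 | (R)-2-chloro-4-(prop-2-en-1-yl)-4-(triethylsilyloxy)cyclopent-2-en-1-one | C=CC[C@]1(O[Si](CC)(CC)CC)C=C(Cl)C(=O)C1 | intermediate
11 | hept-1-ene | C=CCCCCC | starting material
12 | (R)-2-chloro-4-[(2Z)-oct-2-en-1-yl]-4-(triethylsilyloxy)cyclopent-2-en-1-one | CCCCC/C=C\C[C@]1(O[Si](CC)(CC)CC)C=C(Cl)C(=O)C1 | intermediate
13 | methyl hex-5-enoate | C=CCCCC(=O)OC | starting material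
14 | (E)-but-2-enal | C/C=C/C=O | starting material
15 | methyl (E)-7-oxohept-5-enoate | O=C/C=C/CCCC(=O)OC | intermediate
16 | methyl (5E)-7-[(5R)-3-chloro-5-[(2Z)-oct-2-en-1-yl]-2-oxo-5-(triethylsilyloxy)cyclopent-3-en-1-yl]-7-hydroxyhept-5-enoate, diastereomer mixture at C7 and C8 | CCCCC/C=C\C[C@]1(O[Si](CC)(CC)CC)C=C(Cl)C(=O)C1C(O)/C=C/CCCC(=O)OC | intermediate
17 | methanesulfonate of 16 | CCCCC/C=C\C[C@]1(O[Si](CC)(CC)CC)C=C(Cl)C(=O)C1C(OS(C)(=O)=O)/C=C/CCCC(=O)OC | intermediate
18 | methyl (5E,7E)-7-[(2S)-4-chloro-2-[(2Z)-oct-2-en-1-yl]-5-oxo-2-(triethylsilyloxy)cyclopent-3-en-1-ylidene]hept-5-enoate | CCCCC/C=C\C[C@]1(O[Si](CC)(CC)CC)C=C(Cl)C(=O)/C1=C/C=C/CCCC(=O)OC | intermediate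
19 | methyl (5E,7E)-7-[(2S)-4-chloro-2-hydroxy-2-[(2Z)-oct-2-en-1-yl]-5-oxocyclopent-3-en-1-ylidene]hept-5-enoate | CCCCC/C=C\C[C@]1(O)C=C(Cl)C(=O)/C1=C/C=C/CCCC(=O)OC | target

Total steps: 8. Longest linear sequence: 7 (steps 1, 2, 3, 4, 6, 7, 8).

Steps most likely to fail

Step 2. The addition to the vinylogous-ester carbonyl may be slow or poorly face-selective, and the cyclobutenol may ionise before it is silylated. The fallback replaces enantioselective C–C bond formation by a desymmetrising enolisation.
- It sets out from 4. Allylmagnesium bromide (THF, −78 °C) followed by 2,6-lutidine and Et3SiOTf in the same flask gives racemic {[3-ethoxy-1-(prop-2-en-1-yl)cyclobut-2-en-1-yl]oxy}triethylsilane F1.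
- Wet oxalic acid on silica hydrolyses the enol ether to the prochiral ketone 3-(prop-2-en-1-yl)-3-(triethylsilyloxy)cyclobutan-1-one F2.
- Enantioselective deprotonation with C2-symmetric lithium bis(1-phenylethyl)amide (whichever enantiomer delivers the R enol ether) and LiCl in the presence of Me3SiCl (THF, −100 °C) gives (R)-triethyl{[1-(prop-2-en-1-yl)-3-(trimethylsilyloxy)cyclobut-2-en-1-yl]oxy}silane F3.
- F3 takes the place of 7 under the conditions of step 3 and comes back to the route at 10.

Step 3. The carbene may also cyclopropanate the allyl group. Trichloromethyl anion or alkoxide may attack the ring-expanded product before hydrolysis. The strained enol ether may decompose under the basic conditions. The fallback separates the chlorine from the ring expansion.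
- It sets out from 7. Chlorocarbenoid (CH2Cl2, MeLi, Et2O, −30 °C), which adds to enol ethers with a preference for the endo chloride, gives 5-chloro-1-ethoxy-3-(prop-2-en-1-yl)-3-(triethylsilyloxy)bicyclo[2.1.0]pentane F4.
- F4 opens in the same electrocyclic way and after mild aqueous acid gives (R)-4-(prop-2-en-1-yl)-4-(triethylsilyloxy)cyclopent-2-en-1-one F5.
- Nucleophilic epoxidation (H2O2, NaOH, MeOH, 0 °C) gives 4-(prop-2-en-1-yl)-4-(triethylsilyloxy)-6-oxabicyclo[3.1.0]hexan-2-one F6.
- Pyridinium chloride in pyridine opens the epoxide at the α-carbon to 2-chloro-3-hydroxy-4-(prop-2-en-1-yl)-4-(triethylsilyloxy)cyclopentan-1-one F7, which loses water by E1cB elimination and comes back to the route at 10.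

Step 7. The E1cB elimination may show poor control of the C7=C8 geometry, and the allylic mesylate may ionise or be displaced. The fallback replaces the stereorandom aldol and stepwise elimination by a stereospecific pair of reactions.
- It sets out from 12 and 15. The dicyclohexylboron enolate of 12 (c-Hex2BCl, Et3N, Et2O, −78 °C), whose E(O) geometry is forced by the ring, adds to 15 through a Zimmerman–Traxler chair.
- This gives the 7,8-anti aldol methyl (5E)-7-[(5R)-3-chloro-5-[(2Z)-oct-2-en-1-yl]-2-oxo-5-(triethylsilyloxy)cyclopent-3-en-1-yl]-7-hydroxyhept-5-enoate (side chain trans to the silyloxy group) F8.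
- Concerted syn-dehydration with dicyclohexylcarbodiimide and CuCl (toluene, 60 °C) eclipses C6 with C12 and H7 with C9, gives only the (7E) alkene, and comes back to the route at 18.

Further compounds
F1 | step 2 | racemic {[3-ethoxy-1-(prop-2-en-1-yl)cyclobut-2-en-1-yl]oxy}triethylsilane | C=CCC1(O[Si](CC)(CC)CC)C=C(OCC)C1
F2 | step 2 | 3-(prop-2-en-1-yl)-3-(triethylsilyloxy)cyclobutan-1-one | C=CCC1(O[Si](CC)(CC)CC)CC(=O)C1
F3 | step 2 | (R)-triethyl{[1-(prop-2-en-1-yl)-3-(trimethylsilyloxy)cyclobut-2-en-1-yl]oxy}silane | C=CC[C@]1(O[Si](CC)(CC)CC)C=C(O[Si](C)(C)C)C1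
F4 | step 3 | 5-chloro-1-ethoxy-3-(prop-2-en-1-yl)-3-(triethylsilyloxy)bicyclo[2.1.0]pentane | C=CC[C@]1(O[Si](CC)(CC)CC)C2C(Cl)C2(OCC)C1
F5 | step 3 | (R)-4-(prop-2-en-1-yl)-4-(triethylsilyloxy)cyclopent-2-en-1-one | C=CC[C@]1(O[Si](CC)(CC)CC)C=CC(=O)C1
F6 | step 3 | 4-(prop-2-en-1-yl)-4-(triethylsilyloxy)-6-oxabicyclo[3.1.0]hexan-2-one | C=CC[C@]1(O[Si](CC)(CC)CC)C2OC2C(=O)C1
F7 | step 3 | 2-chloro-3-hydroxy-4-(prop-2-en-1-yl)-4-(triethylsilyloxy)cyclopentan-1-one | C=CC[C@]1(O[Si](CC)(CC)CC)C(O)C(Cl)C(=O)C1
F8 | step 7 | 7,8-anti aldol, methyl (5E)-7-[(5R)-3-chloro-5-[(2Z)-oct-2-en-1-yl]-2-oxo-5-(triethylsilyloxy)cyclopent-3-en-1-yl]-7-hydroxyhept-5-enoate | CCCCC/C=C\C[C@]1(O[Si](CC)(CC)CC)C=C(Cl)C(=O)[C@@H]1[C@@H](O)/C=C/CCCC(=O)OC
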